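**Retrosynthetic overview**

- The target is cut back to 5,6-dibromoindole-2-carboxylic acid: C2–Br comes from ipso-bromodecarboxylation and C3–Br from ordinary electrophilic substitution.
- That acid comes from an N-Boc 5,6-dibromoindoline-2-carboxylate by Boc cleavage, dehydrogenation and saponification.
- Key disconnection: N1–C7a and C3–C3a of the five-membered ring, giving 4,5-dibromobenzyne and methyl 2-(Boc-amino)acrylate. The pyrroline ring is the only ring formed; the benzene ring is bought.
- Feature the plan rests on: the benzo ring carries Br on C5 and C6 and H on C4 and C7, so the aryne across C3a–C7a is mirror-symmetric and N1 and C3 can add in either sense with the same result.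
- The aryne precursor (an ortho-silylaryl triflate) comes from 3,4-dibromophenol by iodination at C6, O-silylation, iodine–lithium exchange with retro-Brook shift, and triflation.

Key step: step 4

Assumption: C2 of indolines 9 and 10 is formed without stereocontrol (racemate). Their SMILES show the (S) enantiomer only as a drawing convention, and the centre disappears in step 6; the target has no stereocentre.

**Route**

Step 1
Reactants: 1 3,4-dibromophenol
Product: 2 4,5-dibromo-2-iodophenol
Conditions: NIS (1.05 equiv), TsOH·H2O (10 mol%), MeCN, 0 °C → rt
Reagents that add atoms: N-iodosuccinimide, O=C1CCC(=O)N1I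
Why: Electrophilic aromatic iodination directed ortho/para by the hydroxyl group; the para position (C4) is blocked by bromine and C2 is flanked by OH and Br, so iodine should enter at the open ortho position C6.

Step 2
Reactants: 2 4,5-dibromo-2-iodophenol
Product: 3 (4,5-dibromo-2-iodophenoxy)trimethylsilane
Conditions: HMDS (0.7 equiv), THF, 65 °C; volatiles removed in vacuo, used crude
Reagents that add atoms: hexamethyldisilazane, C[Si](C)(C)N[Si](C)(C)C
Why: O-Silylation of a phenol with a silazane, driven by loss of ammonia, should give the silyl ether cleanly enough to be used without purification.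

Step 3
Reactants: 3 (4,5-dibromo-2-iodophenoxy)trimethylsilane
Product: 6 4,5-dibromo-2-(trimethylsilyl)phenyl trifluoromethanesulfonate, via aryllithium 4 (not isolated), via lithium phenoxide 5 (not isolated)
Conditions: n-BuLi (1.05 equiv), THF, −100 °C → −80 °C; then Tf2O (1.2 equiv), −100 °C → rt
Reagents that add atoms: trifluoromethanesulfonic anhydride, O=S(=O)(OS(=O)(=O)C(F)(F)F)C(F)(F)F
Why: Iodine–lithium exchange is far faster than bromine–lithium exchange at −100 °C, the ortho-lithiated aryl silyl ether 4 undergoes an anionic 1,3-retro-Brook O→C silyl shift to phenoxide 5, and 5 is O-sulfonylated by Tf2O (the standard one-flask route to ortho-silylaryl triflates).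

Step 4
Reactants: 6 4,5-dibromo-2-(trimethylsilyl)phenyl trifluoromethanesulfonate (1.5 equiv); 7 methyl 2-[(tert-butoxycarbonyl)amino]acrylate (1.0 equiv)
Product: 9 rac-1-tert-butyl 2-methyl 5,6-dibromo-2,3-dihydro-1H-indole-1,2-dicarboxylate, via 4,5-dibromobenzyne 8 (not isolated)
Conditions: tetrabutylammonium difluorotriphenylsilicate (TBAT, 2.0 equiv), THF, rt
Reagents that add atoms: none
Why: Fluoride attacks silicon of 6 and 1,2-elimination of triflate releases aryne 8; the carbamate nitrogen of 7 adds to one aryne carbon (N1–C7a), the ortho aryl anion adds to the acrylate β-carbon (C3–C3a), and the resulting ester enolate is protonated at C2. This is the known fluoride-triggered formal [3+2] aryne annulation of N-carbamoyl dehydroamino esters to indoline-2-carboxylates. The pyrroline ring (N1–C2–C3–C3a–C7a) closes by a formally 5-endo-trig conjugate addition of the aryl anion onto the captodative alkene, or its concerted asynchronous equivalent. The C2 stereocentre arises from unselective protonation of the enolate, so 9 should be racemic, which does not matter because C2 becomes sp2 in step 6. No regiocontrol is needed because the aryne is mirror-symmetric (Br on the future C5 and C6, H on C4 and C7). The step does need ring closure to outrun protonation of the aryl anion; this is helped by the intramolecular acceptor, by the anhydrous fluoride source, and by the anion sitting between N and a C–H, so it cannot expel bromide to form a second aryne.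

Step 5
Reactants: 9 rac-1-tert-butyl 2-methyl 5,6-dibromo-2,3-dihydro-1H-indole-1,2-dicarboxylate
Product: 10 rac-methyl 5,6-dibromo-2,3-dihydro-1H-indole-2-carboxylate
Conditions: TFA/CH2Cl2 (1:4), 0 °C → rt; aq. NaHCO3 work-up
Reagents that add atoms: none
Why: Acidolytic Boc cleavage (loss of the tert-butyl cation, then decarboxylation of the carbamic acid) leaves the methyl ester and aryl bromides untouched and frees the N–H, which makes the indoline easier to dehydrogenate.

Step 6
Reactants: 10 rac-methyl 5,6-dibromo-2,3-dihydro-1H-indole-2-carboxylate
Product: 11 methyl 5,6-dibromo-1H-indole-2-carboxylate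
Conditions: DDQ (1.2 equiv), toluene, 80 °C
Reagents that add atoms: none
Why: Quinone dehydrogenation of an indoline (hydride abstraction followed by proton loss) is driven by the gain of pyrrole aromaticity and should give the indole-2-carboxylate, erasing the C2 stereocentre.

Step 7
Reactants: 11 methyl 5,6-dibromo-1H-indole-2-carboxylate
Product: 12 5,6-dibromo-1H-indole-2-carboxylic acid
Conditions: LiOH·H2O (3 equiv), THF/MeOH/H2O, 40 °C; then 1 M HCl to pH 2
Reagents that add atoms: lithium hydroxide, [Li+].[OH-]
Why: Saponification of the methyl ester by acyl substitution; the indole N–H is only deprotonated reversibly and the aryl bromides are inert to aqueous hydroxide.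

Step 8
Reactants: 12 5,6-dibromo-1H-indole-2-carboxylic acid
Product: 14 2,3,5,6-tetrabromo-1H-indole, via 3,5,6-tribromoindole-2-carboxylic acid 13 (not isolated)
Conditions: NBS (2.1 equiv, two portions), anhydrous DMF, 0 °C → rt, dark; aq. Na2S2O3 work-up
Reagents that add atoms: N-bromosuccinimide, O=C1CCC(=O)N1Br
Why: Electrophilic bromination first takes the most nucleophilic position C3 to give 13, and the second bromonium equivalent replaces the C2 carboxyl group with loss of CO2 (ipso-bromodecarboxylation of a heteroaryl carboxylic acid, by direct ipso attack or through the 3,3-dibromoindolenine and a 1,2-bromine shift), while C4 and C7 are deactivated by the adjacent bromines.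

**Compound list**

1 | 3,4-dibromophenol | Oc1ccc(Br)c(Br)c1 | starting material
2 | 4,5-dibromo-2-iodophenol | Oc1cc(Br)c(Br)cc1I | intermediate
3 | (4,5-dibromo-2-iodophenoxy)trimethylsilane | C[Si](C)(C)Oc1cc(Br)c(Br)cc1I | intermediate
4 | [4,5-dibromo-2-(trimethylsilyloxy)phenyl]lithium (not isolated) | C[Si](C)(C)Oc1cc(Br)c(Br)cc1[Li] | intermediate
5 | lithium 4,5-dibromo-2-(trimethylsilyl)phenoxide (not isolated) | [Li+].[O-]c1cc(Br)c(Br)cc1[Si](C)(C)C | intermediate
6 | 4,5-dibromo-2-(trimethylsilyl)phenyl trifluoromethanesulfonate | C[Si](C)(C)c1cc(Br)c(Br)cc1OS(=O)(=O)C(F)(F)F | intermediate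
7 | methyl 2-[(tert-butoxycarbonyl)amino]acrylate | C=C(NC(=O)OC(C)(C)C)C(=O)OC | starting material
8 | 4,5-dibromobenzyne (1,2-dibromo-4,5-didehydrobenzene, not isolated) | BrC1=CC#CC=C1Br | intermediate
9 | rac-1-tert-butyl 2-methyl 5,6-dibromo-2,3-dihydro-1H-indole-1,2-dicarboxylate (racemic, (S) enantiomer drawn) | COC(=O)[C@@H]1Cc2cc(Br)c(Br)cc2N1C(=O)OC(C)(C)C | intermediate
10 | rac-methyl 5,6-dibromo-2,3-dihydro-1H-indole-2-carboxylate (racemic, (S) enantiomer drawn) | COC(=O)[C@@H]1Cc2cc(Br)c(Br)cc2N1 | intermediate
11 | methyl 5,6-dibromo-1H-indole-2-carboxylate | COC(=O)c1cc2cc(Br)c(Br)cc2[nH]1 | intermediate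
12 | 5,6-dibromo-1H-indole-2-carboxylic acid | OC(=O)c1cc2cc(Br)c(Br)cc2[nH]1 | intermediate
13 | 3,5,6-tribromo-1H-indole-2-carboxylic acid (not isolated) | OC(=O)c1[nH]c2cc(Br)c(Br)cc2c1Br | intermediate
14 | 2,3,5,6-tetrabromo-1H-indole | Brc1cc2[nH]c(Br)c(Br)c2cc1Br | target

**Step count**

Total steps: 8. Longest linear sequence: 8 steps (1 → 14); 7 is bought and enters at step 4.

**Steps most likely to fail, with fallbacks**

Step 4. The risk is that the aryl anion formed after N-arylation is protonated, or takes the Boc carbonyl by acyl transfer, before it closes onto the acrylate. The aryne may also be consumed by ene reaction or oligomerisation, so that open-chain N-aryl enamide builds up instead of the indoline. The fallback forms the same two bonds stepwise with metal catalysis and no aryne. It sets out from 7: a Heck reaction with 1,2-dibromo-4,5-diiodobenzene (3 equiv; Pd(OAc)2, Bu4NCl, NaHCO3, DMF, 80 °C), in which C–I reacts and C–Br does not, should give methyl (Z)-2-[(tert-butoxycarbonyl)amino]-3-(4,5-dibromo-2-iodophenyl)acrylate F1, with NHBoc and the iodoarene cis (C3–C3a bond). Intramolecular Goldberg amidation at the remaining C–I (CuI, N,N'-dimethylethylenediamine, K3PO4, toluene, 80 °C) should then close N1–C7a to give 1-tert-butyl 2-methyl 5,6-dibromo-1H-indole-1,2-dicarboxylate F2. TFA/CH2Cl2 removes Boc to give 11, where the route is rejoined and the dehydrogenation is no longer needed. The symmetric diiodide fixes the 5,6-dibromo pattern just as the symmetric aryne does.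

Step 8. The risk is that the second bromination stalls at 13, or that adventitious water attacks the 3-bromoindolenine and diverts the material to oxindole-type over-oxidation instead of ipso substitution with loss of CO2. The fallback sets out from 12: silver-catalysed protodecarboxylation (Ag2CO3 10 mol%, AcOH, DMSO, 120 °C) should give 5,6-dibromo-1H-indole F3. NBS (1 equiv, DMF, 0 °C) then brominates C3 to 3,5,6-tribromo-1H-indole F4, and a second equivalent of NBS (THF, −78 °C → rt) brominates C2 through the 3,3-dibromoindolenine and a 1,2-bromine shift, arriving at 14.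

Step 3. The risk is bromine–lithium exchange competing with iodine–lithium exchange, which would scramble halogens and could form an aryne from an ortho-bromoaryllithium; intermolecular proton or silyl transfer could also intervene before the retro-Brook shift. The fallback uses magnesium instead of lithium and an intermolecular C-silylation. It sets out from 3: iodine–magnesium exchange with iPrMgCl·LiCl (THF, −40 °C), which leaves aryl bromides untouched, should give [4,5-dibromo-2-(trimethylsilyloxy)phenyl]magnesium chloride F5. Quenching with Me3SiCl (→ rt) should give [4,5-dibromo-2-(trimethylsilyl)phenoxy]trimethylsilane F6; a retro-Brook shift of F5 followed by O-silylation leads to the same compound. K2CO3 in MeOH at 0 °C cleaves the O–Si bond to 4,5-dibromo-2-(trimethylsilyl)phenol F7, and Tf2O/pyridine (CH2Cl2, 0 °C) gives 6, where the route is rejoined.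

**Further compounds**

F1 | step 4 | methyl (Z)-2-[(tert-butoxycarbonyl)amino]-3-(4,5-dibromo-2-iodophenyl)acrylate | COC(=O)/C(NC(=O)OC(C)(C)C)=C/c1cc(Br)c(Br)cc1I
F2 | step 4 | 1-tert-butyl 2-methyl 5,6-dibromo-1H-indole-1,2-dicarboxylate | COC(=O)c1cc2cc(Br)c(Br)cc2n1C(=O)OC(C)(C)C
F3 | step 8 | 5,6-dibromo-1H-indole | Brc1cc2cc[nH]c2cc1Br
F4 | step 8 | 3,5,6-tribromo-1H-indole | Brc1c[nH]c2cc(Br)c(Br)cc12
F5 | step 3 | [4,5-dibromo-2-(trimethylsilyloxy)phenyl]magnesium chloride | C[Si](C)(C)Oc1cc(Br)c(Br)cc1[Mg]Cl
F6 | step 3 | [4,5-dibromo-2-(trimethylsilyl)phenoxy]trimethylsilane | C[Si](C)(C)Oc1cc(Br)c(Br)cc1[Si](C)(C)C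
F7 | step 3 | 4,5-dibromo-2-(trimethylsilyl)phenol | C[Si](C)(C)c1cc(Br)c(Br)cc1O
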